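Amounts come first, because a flask can't give more product than its charges contain.

| setting | violet | ash | alder | larch | birch | elm |
|---|---|---|---|---|---|---|
| substrate | 0.50 M | 0.50 M | 0.50 M | 0.50 M | 0.50 M | 0.50 M |
| coupling partner | 0.49 M | 0.400 M | 0.600 M | 1.00 M | 1.50 M | 2.50 M |
| initiator | 12 mM | 12 mM | 12 mM | 12 mM | 12 mM | 12 mM |
| remark | run made earlier |  |  |  |  |  |
| time |  | 30 d | 30 d | 30 d | 30 d | 30 d |

- violet (time / d: product / %, substrate / %): 2.50: 45, 60; 5.00: 59, 41; 8.00: 67, 37; 10.0: 71, 26; 12.0: 72, 24; 15.0: 73, 25

(standard deviation of a reading: 2 percentage points)

- candidate steps: coupling partner + first chain carrier -> product + second chain carrier; 2 second chain carrier -> ended chains; initiator -> 2 initiating radical; substrate + initiating radical -> capped initiator + first chain carrier; substrate + second chain carrier -> released group + first chain carrier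
- "hardly changes" means that all values lie within two and a half points (for a concentration: within two and a half percent of the largest)

* [product] at the end for ash, alder, larch, birch, elm, in this order
* how the row runs (rises all the way / rises, then falls / falls, then rises / hardly changes / falls all the way)

Write the balance of the smaller charge. By the candidate steps each product costs one coupling partner, so in ash c(coupling partner) is 0.400 M minus c(product). The ceiling on c(product) is the smaller of the substrate and partner charges, and in ash that is the partner (the limiting reagent by charge): 0.400 M. In alder the same rule gives the substrate charge, 0.500 M, and the richer flasks keep that substrate charge as their ceiling.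

The bound from below is a reading. The last violet reading, at 15.0 d, is 73% of the substrate, which is 0.365 M, and by the balance the violet run then still held 0.125 M of partner. Ash has partner for that amount with 0.0350 M to spare, so I take the reading as my floor. That is as tight as I can go: I put ash between 0.365 M and 0.400 M, and the other flasks between 0.365 M and 0.50 M. This bracket doesn't tell you how the row runs.

The forecast gives 0.365 M at each point, so the row hardly changes. Of ash it says: “Ash has 0.400 M partner, just enough, though it could fall slightly short.” That value sits on my floor, under the ash ceiling.

The flasks give 0.398 M, 0.398 M, 0.398 M, 0.398 M and 0.398 M, so the row hardly changes.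

    coupling partner + first chain carrier → product + second chain carrier (k = 1.30 × 10⁵ /M/h)
    2 second chain carrier → ended chains (k = 3.90 × 10⁶ /M/s)
    initiator → 2 initiating radical (k = 0.0120 /h)
    substrate + initiating radical → capped initiator + first chain carrier (k = 3.80 × 10⁶ /M/h)
    substrate + second chain carrier → released group + first chain carrier (k = 90000 /M/h)

Ash stands at its ceiling of 0.400 M, with 0.543% of its partner charge left at 30.0 d. The forecast lies 0.0330 M below ash and 0.0330 M below elm. Alder stands 0.102 M under its ceiling of 0.500 M, with 20.4% of its substrate and 33.7% of its partner left, while its initiator is down to 0.0177% of its charge.

The earlier runs and the new flask were computed for substances that don't exist; noise was put on by code.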